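(All runs are calculated on assumed constants; the scatter is artificial.)

Set the impurity against the carrier first: the teal run and the flask hold the same 0.15 mM of impurity on different loadings.

- teal: starting material 10 mM; salt in the second phase 3 equiv; spent carrier 16 mol%; impurity 0.15 mM; run made earlier
- flask: starting material 10 mM; salt in the second phase 3.00 equiv; spent carrier 7.9 mol%; impurity 0.15 mM; volume of the second phase over the first 1.0

teal run (percent of the starting material charged)

| time / min | target / % | starting material / % |
|---|---|---|
| 2.50 | 4.0 | 38.8 |
| 4.00 | 5.0 | 26.7 |
| 6.00 | 8.2 | 19.8 |
| 8.00 | 11.7 | 15.0 |
| 12.0 | 13.7 | 8.8 |
| 20.0 | 16.3 | 3.0 |
| 30.0 | 15.9 | 0.4 |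

(each reading ± 1 percentage point)

- charges count per volume of the first phase; a concentration in a rate is the amount of a species over the volume of its own phase; every rate counts per litre of the first phase
- the numbers in the tables scatter by 1 percentage point (one standard deviation)
- the earlier runs hold the two phases in the same ratio of volumes as the flask asked about
- no earlier run changes the charge of salt in the second phase; that part of a forecast is a guess

* apparent order in salt in the second phase when 20% of the starting material are converted (percent change of the rate of making target for one percent more salt in the second phase charged)

The impurity share, the charge of impurity over the charge of carrier 19.0%, was the fraction of the catalyst I suspected a one-to-one poison could take in the flask; in the teal run it was 9.37%. My doubt was whether that debt still mattered at 20% conversion, so I needed a clock.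

In the teal run, target read 4.0% against 61.2% of starting material lost by 2.50 min, and I tried a loss second order in [starting material]. That reading gave a slope of 0.0631 mM⁻¹ min⁻¹, and the reading at 8.00 min gave 0.0708 mM⁻¹ min⁻¹, so the objection that the slope might drift did not overturn it. For the flask this put 20% conversion at 0.396 min.

Next I estimated how fast carrier is activated. Assuming the teal run had paid its impurity by 2.50 min, target plus impurity gave 0.138 min⁻¹ per carrier, at the same equivalents of salt as the flask. Dividing the share by this gave a clearing time of 1.38 min for the flask, longer than the clock. The objection is that activated carrier standing idle goes uncounted in that figure, so this clearing time is an estimate that may run long, and the true one may lie near the clock. The flask could still be paying its debt at that moment, and with the charge of impurity held, activated carrier beyond the debt changes by a larger percentage than activated carrier as a whole. I committed to an order above one and, by judgement, put it near 2.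

The forecast differed, giving 0.7: “Loaded carrier would then scale almost linearly with salt, though partial saturation of the exchange step would pull the order below one”.

The flask gave 1.7.

    2 starting material → homo dimer (k = 30.0 L mol⁻¹ min⁻¹)
    fresh carrier + impurity → spent catalyst (k = 1.50 × 10⁵ L mol⁻¹ min⁻¹)
    spent carrier + salt in the second phase ⇌ fresh carrier + spent salt in the second phase (K = 0.570, k = 20.0 L mol⁻¹ min⁻¹)
    starting material + fresh carrier → target + spent carrier (k = 51.0 L mol⁻¹ min⁻¹)

With impurity as charged, fresh carrier in the flask went to spent catalyst at 1400 h⁻¹ per fresh carrier, far faster than the 30.6 h⁻¹ at which it met starting material as charged, and at 20% conversion the catalyst held 6.03% fresh carrier and 15.4% spent catalyst, less than the impurity share of 19.0%. With twice the spent carrier in the flask, the share falls to 9.50%, and the rate in that run was higher by a factor of 3.83.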